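**Conventions and assumption**

- Ring letters: A is the 2,4,6-trihydroxyphenyl end, H the 3,4,5-trihydroxyphenyl end. In rings B, D and F, C1 carries the oxygen to the preceding ring, C4 the oxygen to the following ring, and C3 and C5 carry OH. In rings C, E and G, C1 carries the oxygen to the preceding ring, C2 the oxygen to the following ring, C3–C5 carry OH and C6 is CH.
- Ar-ABC = 6-[2,6-dimethoxy-4-(2,4,6-trimethoxyphenoxy)phenoxy]-2,3,4-trimethoxyphenyl (rings A–B–C, bonded through ring C).
- Ar-EFGH = 2-{3,5-dimethoxy-4-[3,4,5-trimethoxy-2-(3,4,5-trimethoxyphenoxy)phenoxy]phenoxy}-3,4,5-trimethoxyphenyl (rings E–F–G–H, bonded through ring E).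
- Assumption: 5-fluoro-1,2,3-trimethoxybenzene (1) and 5-iodo-1,2,3-trimethoxybenzene (22) are taken as purchasable arenes; fluoroaldehyde 2 is made from 1 because it is not expected to be a stock item.

## Analysis of the target

CNP0206369.0 (34) is an achiral, linear octamer of oxygenated benzene rings, C48H34O28. Rings A to H are joined by seven diaryl ether oxygens and carry twenty-one free phenolic hydroxyls; there is no stereocentre, so nothing has to be set or related. Ring A is a 2,4,6-trihydroxyphenyl ether, rings B, D and F are 3,5-dihydroxy-1,4-phenylenedioxy units, rings C, E and G are pentaoxygenated with two ortho ether oxygens and three contiguous hydroxyls, and ring H is 3,4,5-trihydroxyphenyl. Every ether oxygen leaves one ring from a carbon flanked by two oxygenated carbons and enters the next ring at a carbon with at least one free ortho position, so each link is hindered on one side and electron-rich on both. The free polyphenol, with four pyrogallol-type triads, is oxidised by air as soon as it is deprotonated, so all hydroxyls must stay masked until the last step, which must be run and worked up acidic and oxygen-free. The difficulty is therefore regiochemical and strategic: twenty-eight oxygens must be placed, seven hindered C–O–C bonds made, and a chain of eight rings kept from becoming one long linear sequence. The strategy rests on ring D: its oxygens on C1, C3 and C5 form the 1,3,5-pattern of a folded 3,5-dioxohexanoate, the C1 oxygen is arylated by ring C, and C4, the carbon between the two free hydroxyls, carries the oxygen to ring E. Forming the C3–C4 bond of ring D by an intramolecular Claisen condensation creates the central ring with both of its ether bonds already in place and divides the octamer into a trimer A–B–C and a tetramer E–F–G–H.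

## Retrosynthetic reasoning

**34 to 33.** The nineteen O–CH3 bonds are cut last. Methyl ethers are chosen because the building blocks 3, 4, 11 and 22 are bought as methyl ethers and because they survive every base, peracid and copper step. The two ring D hydroxyls are born free in 33 and need no protection. The forward step must cleave all alkyl–oxygen bonds without touching the aryl–oxygen–aryl bonds.

**33 to 31 (through 32).** The C3–C4 bond of ring D is cut. This is the only C–C disconnection of ring D that turns both of its ether-bearing carbons into carbons where oxygen can be introduced by simple substitution: C4 becomes an aryloxymethyl ketone carbon and C1 a vinylogous ester carbon. The open chain is stored as the 2-pyrone 31, which is stable and fixes the double bond so that ester carbon and ketone side chain stay cis. The forward step must open the lactone with an alkoxide and close the carbocycle by Claisen condensation before the vinylogous aryloxy group is exchanged.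

**31 to 30 and 10.** The C4–O bond of the pyrone is cut. What would be a hindered diaryl ether on an unactivated ring D is made instead as a vinylogous ester by addition–elimination of the hindered phenoxide of 10 on the sulfonate 30. This is the point of convergence of trimer and tetramer.

**30 to 29 to 28, then 28 to 26 and 27, then 26 to 24 and 25.** The sulfonate comes from the 4-hydroxy-2-pyrone 29, the lactone C–O bond of 29 from the 3,5-dioxo ester 28, and the C4–C5 bond of 28 from a Claisen acylation of the dianion of 27 by ester 26. The O–CH2 bond of 26 is an SN2 alkylation of phenol 24 by 25; this bond ends as the ring D C4–O–ring E ether.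

**10 to 8 to 7 and 2; 7 to 5 to 3 and 4; 2 to 1.** Each diaryl ether is cut so that the hindered ring is the phenoxide and the other ring is a fluoroarene activated by an aldehyde ortho or para to fluorine. The aldehyde is then converted by peracid oxidation into the next hindered phenol, so the formyl group serves twice: as activator and as latent hydroxyl. Block 4 supplies ring B and block 2, from formylation of 1, supplies ring C.

**24 to 23 to 21 and 22; 21 to 19 to 18 and 2; 18 to 16 to 15 and 4; 15 to 13 to 12 to 11.** The tetramer is grown from ring E towards ring H. Only in this direction is the nucleophile always the hindered phenoxide and the electrophile always one of the activated blocks 2 and 4; the reverse direction would require displacing fluoride from a carbon flanked by two methoxy groups. The C1 oxygen of ring E must stay distinguishable and is carried as a benzyl ether from 12 onwards. Ring H has no position for an activating group that could end as hydrogen, so it is attached in one step by copper-catalysed coupling of 21 with 22.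

## Alternatives that were turned down

**Alternative 1:** Ring B would be cut at two C–C bonds into a two-carbon unit, the aryl ynol ether A2 (2-(ethynyloxy)-1,3,5-trimethoxybenzene), which already holds the A–B ether oxygen, and a four-carbon unit, cyclobutenone A3 (3-methoxy-4-[(tert-butyldimethylsilyl)oxy]cyclobut-2-en-1-one).
- Forward key step: on heating, A3 opens to a vinylketene that adds [2+2] to A2; the resulting 2-vinylcyclobutenone opens again (4π), the dienylketene closes (6π) and tautomerises to phenol A1 (2-[(tert-butyldimethylsilyl)oxy]-3-methoxy-5-(2,4,6-trimethoxyphenoxy)phenol).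
- For it: the benzannulation is an established reaction class with alkoxy- and siloxyalkynes, so it is less speculative than the ring D closure chosen here. It also delivers the three contiguous oxygens of ring B in three different states.
- Against it: ring B is the second ring from one end, so A1 is only a dimer; six rings and five ether bonds would still have to be added one after another. A1 does the same job as dimer phenol 7, which takes two steps from 3 and 4. The differentiation of the two meta oxygens is of no use because both are hydroxyls in 34. A2 and A3 each need several steps, and the silyl ether must come off before the hindered oxygen is arylated by ring C in the same SNAr the chosen route uses.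
- Comparison: stronger on precedent, weaker on convergence and step count. The chosen strategy spends its one ring synthesis on the central ring, where it halves the molecule.

**Alternative 2:** Ring C would be cut between the carbon bearing the oxygen to ring B and the carbon bearing the oxygen to ring D, leading back to the racemic cyclobutenone A5 (4-{(Z)-2-[2,6-dimethoxy-4-(2,4,6-trimethoxyphenoxy)phenoxy]ethenyl}-2,3,4-trimethoxycyclobut-2-en-1-one).
- Forward key step: thermolysis opens the four-membered ring to a dienylketene; 6π closure joins the ketene carbon to the aryloxy-bearing vinyl carbon and tautomerisation gives A4, which is identical with trimer phenol 10.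
- For it: the three adjacent methoxy groups and the phenolic oxygen come from a squaric ester, so the oxygenation pattern is settled by construction, and the phenol appears free exactly where ring D must be attached. It also avoids the slow SNAr on the deactivated fluoroaldehyde 2; on that point it is stronger than steps 4 and 5.
- Against it: A5 needs a (Z)-2-aryloxyvinyl organometallic made from 7, threatened by β-elimination of the aryloxide, then addition to the squaric ester and O-methylation of a tertiary alkoxide. That is about five steps where the chosen route needs two from 7, and only the Z isomer can close.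
- Comparison: the outcome is the same trimer 10, and the central problem of joining trimer and tetramer through ring D is untouched. It could at best replace steps 4 and 5 inside the chosen plan.

**Alternative 3:** Ring A would be cut between its ether-bearing carbon and a neighbouring hydroxyl-bearing carbon, leading back to the dioxo ester A7 (methyl 6-aryloxy-3,5-dioxohexanoate whose aryl group is the nonadeca-O-methyl heptamer of rings B to H).
- Forward key step: NaOMe deprotonates the aryloxymethyl ketone carbon, which attacks the ester carbonyl (C6 to C1), and enolisation gives A6, the octamer with the ring A triol free and rings B to H as methyl ethers.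
- For it: it uses the same Claisen logic as the chosen step but is closer to precedent. The substrate is a true 3,5-dioxo ester, there is no vinylogous aryloxy group to be exchanged and no pyrone to prepare and reopen. On the chemical risk of the cyclisation itself it is at least as strong.
- Against it: ring A is terminal and is the one ring that can be bought complete as 3. Rings B to H would first have to be joined in a single linear series of about thirteen operations, and the uncertain closure would then fall on the most valuable intermediate. A free 3,5-dioxo ester also lactonises readily to a 4-hydroxy-2-pyrone (the reaction used on purpose in step 17), whose anion is a stable dead end under methoxide. The C6 carbanion must form on a chain that is already deprotonated between the carbonyls, whereas in 32 the C3 oxygen is an ether.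
- Comparison: the chosen strategy applies the same bond formation at ring D and gains convergence (trimer plus tetramer, and a fallback that re-uses the trimer). It pays with the exchange risk at the vinylogous ester.

Key step: step 20

## Route

Step 1
Reactants: 1 5-fluoro-1,2,3-trimethoxybenzene
Product: 2 6-fluoro-2,3,4-trimethoxybenzaldehyde
Conditions: Cl2CHOMe, TiCl4, CH2Cl2, −10 to 0 °C; then ice/aq. HCl
Reagents that add atoms: dichloromethyl methyl ether, COC(Cl)Cl (formyl carbon); water, O (carbonyl oxygen on hydrolysis)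
Why: Rieche formylation; the two free positions of 1 are equivalent, each ortho to one methoxy group and para to another, so a single aldehyde should form, and TiCl4 at low temperature is strong enough to overcome the ortho-fluorine deactivation without cleaving methyl ethers.

Step 2
Reactants: 3 2,4,6-trimethoxyphenol; 4 4-fluoro-2,6-dimethoxybenzaldehyde
Product: 5 2,6-dimethoxy-4-(2,4,6-trimethoxyphenoxy)benzaldehyde
Conditions: Cs2CO3, DMSO, 90 °C, argon
Reagents that add atoms: none
Why: SNAr by addition–elimination; the fluorine of 4 is para to the formyl group and meta to both methoxy groups, so the hindered but electron-rich phenoxide of 3 should displace it through an aldehyde-stabilised Meisenheimer intermediate.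

Step 3
Reactants: 5 2,6-dimethoxy-4-(2,4,6-trimethoxyphenoxy)benzaldehyde
Product: 7 2,6-dimethoxy-4-(2,4,6-trimethoxyphenoxy)phenol, via aryl formate 6 (not isolated)
Conditions: mCPBA, CH2Cl2, 0 °C to rt; aq. NaHCO3 wash; then K2CO3 (cat.), MeOH, rt
Reagents that add atoms: 3-chloroperbenzoic acid, OOC(=O)c1cccc(Cl)c1
Why: Dakin-type Baeyer–Villiger oxidation; in the Criegee intermediate the aryl group with two ortho and one para oxygen migrates in preference to hydride, and the formate is removed by transesterification so that the new hindered phenol is exposed only after the oxidant is gone.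

Step 4
Reactants: 7 2,6-dimethoxy-4-(2,4,6-trimethoxyphenoxy)phenol; 2 6-fluoro-2,3,4-trimethoxybenzaldehyde
Product: 8 6-[2,6-dimethoxy-4-(2,4,6-trimethoxyphenoxy)phenoxy]-2,3,4-trimethoxybenzaldehyde
Conditions: Cs2CO3, DMSO, 120 °C, argon
Reagents that add atoms: none
Why: SNAr on an ortho-fluorobenzaldehyde; the fluorine-bearing carbon has one free ortho position, which lets the hindered phenoxide approach, and the cesium phenoxide in DMSO at higher temperature compensates for the deactivating para-methoxy group.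

Step 5
Reactants: 8 6-[2,6-dimethoxy-4-(2,4,6-trimethoxyphenoxy)phenoxy]-2,3,4-trimethoxybenzaldehyde
Product: 10 6-[2,6-dimethoxy-4-(2,4,6-trimethoxyphenoxy)phenoxy]-2,3,4-trimethoxyphenol, via aryl formate 9 (not isolated)
Conditions: mCPBA, CH2Cl2, 0 °C to rt; aq. NaHCO3 wash; then K2CO3 (cat.), MeOH, rt
Reagents that add atoms: 3-chloroperbenzoic acid, OOC(=O)c1cccc(Cl)c1
Why: Dakin-type Baeyer–Villiger oxidation as in step 3; the aldehyde flanked by a methoxy and an aryloxy group sits on the most electron-rich ring, so aryl migration should again be clean and give the trimer phenol with its hydroxyl on ring C at C2.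

Step 6
Reactants: 11 3,4,5-trimethoxyphenol
Product: 12 5-(benzyloxy)-1,2,3-trimethoxybenzene
Conditions: BnBr, K2CO3, DMF, rt
Reagents that add atoms: benzyl bromide, BrCc1ccccc1
Why: Williamson ether synthesis; the benzyl ether marks the future ring E C1 oxygen, withstands carbonate in hot DMSO, peracid and copper, and is later removed by hydrogenolysis without affecting methyl or diaryl ethers.

Step 7
Reactants: 12 5-(benzyloxy)-1,2,3-trimethoxybenzene
Product: 13 6-(benzyloxy)-2,3,4-trimethoxybenzaldehyde
Conditions: POCl3, DMF, 0 to 60 °C; then aq. NaOAc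
Reagents that add atoms: N,N-dimethylformamide, CN(C)C=O (formyl carbon); water, O (carbonyl oxygen on hydrolysis of the iminium salt)
Why: Vilsmeier–Haack formylation; the two free positions of the tetraalkoxybenzene are equivalent and strongly activated, so one aldehyde should form, and it deactivates the ring against a second formylation.

Step 8
Reactants: 13 6-(benzyloxy)-2,3,4-trimethoxybenzaldehyde
Product: 15 6-(benzyloxy)-2,3,4-trimethoxyphenol, via aryl formate 14 (not isolated)
Conditions: mCPBA, CH2Cl2, 0 °C to rt; aq. NaHCO3 wash; then K2CO3 (cat.), MeOH, rt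
Reagents that add atoms: 3-chloroperbenzoic acid, OOC(=O)c1cccc(Cl)c1
Why: Dakin-type Baeyer–Villiger oxidation as in step 3; it places the free hydroxyl on the ring E carbon that must carry ring F, next to the benzyl-protected oxygen.

Step 9
Reactants: 15 6-(benzyloxy)-2,3,4-trimethoxyphenol; 4 4-fluoro-2,6-dimethoxybenzaldehyde
Product: 16 4-[6-(benzyloxy)-2,3,4-trimethoxyphenoxy]-2,6-dimethoxybenzaldehyde
Conditions: Cs2CO3, DMSO, 90 °C, argon
Reagents that add atoms: none
Why: SNAr as in step 2, with the hindered phenoxide of 15 displacing the para-activated fluoride of 4 to form the E–F ether.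

Step 10
Reactants: 16 4-[6-(benzyloxy)-2,3,4-trimethoxyphenoxy]-2,6-dimethoxybenzaldehyde
Product: 18 4-[6-(benzyloxy)-2,3,4-trimethoxyphenoxy]-2,6-dimethoxyphenol, via aryl formate 17 (not isolated)
Conditions: mCPBA, CH2Cl2, 0 °C to rt; aq. NaHCO3 wash; then K2CO3 (cat.), MeOH, rt
Reagents that add atoms: 3-chloroperbenzoic acid, OOC(=O)c1cccc(Cl)c1
Why: Dakin-type Baeyer–Villiger oxidation as in step 3; the benzyl ether is inert to the peracid and the ring F aldehyde becomes the hindered ring F phenol.

Step 11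
Reactants: 18 4-[6-(benzyloxy)-2,3,4-trimethoxyphenoxy]-2,6-dimethoxyphenol; 2 6-fluoro-2,3,4-trimethoxybenzaldehyde
Product: 19 6-{4-[6-(benzyloxy)-2,3,4-trimethoxyphenoxy]-2,6-dimethoxyphenoxy}-2,3,4-trimethoxybenzaldehyde
Conditions: Cs2CO3, DMSO, 120 °C, argon
Reagents that add atoms: none
Why: SNAr on the ortho-fluorobenzaldehyde as in step 4; it forms the F–G ether and places the formyl group where ring G must later carry ring H.

Step 12
Reactants: 19 6-{4-[6-(benzyloxy)-2,3,4-trimethoxyphenoxy]-2,6-dimethoxyphenoxy}-2,3,4-trimethoxybenzaldehyde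
Product: 21 6-{4-[6-(benzyloxy)-2,3,4-trimethoxyphenoxy]-2,6-dimethoxyphenoxy}-2,3,4-trimethoxyphenol, via aryl formate 20 (not isolated)
Conditions: mCPBA, CH2Cl2, 0 °C to rt; aq. NaHCO3 wash; then K2CO3 (cat.), MeOH, rt
Reagents that add atoms: 3-chloroperbenzoic acid, OOC(=O)c1cccc(Cl)c1
Why: Dakin-type Baeyer–Villiger oxidation as in step 5, giving the ring G phenol.

Step 13
Reactants: 21 6-{4-[6-(benzyloxy)-2,3,4-trimethoxyphenoxy]-2,6-dimethoxyphenoxy}-2,3,4-trimethoxyphenol; 22 5-iodo-1,2,3-trimethoxybenzene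
Product: 23 1-(benzyloxy)-2-{3,5-dimethoxy-4-[3,4,5-trimethoxy-2-(3,4,5-trimethoxyphenoxy)phenoxy]phenoxy}-3,4,5-trimethoxybenzene
Conditions: CuI (10 mol %), picolinic acid (20 mol %), K3PO4, DMSO, 90 °C, argon
Reagents that add atoms: none
Why: Ligand-accelerated Ullmann diaryl ether synthesis; a hindered phenoxide with an unhindered aryl iodide is the favourable pairing for copper-catalysed O-arylation, and ring H is attached complete in one step.

Step 14
Reactants: 23 1-(benzyloxy)-2-{3,5-dimethoxy-4-[3,4,5-trimethoxy-2-(3,4,5-trimethoxyphenoxy)phenoxy]phenoxy}-3,4,5-trimethoxybenzene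
Product: 24 2-{3,5-dimethoxy-4-[3,4,5-trimethoxy-2-(3,4,5-trimethoxyphenoxy)phenoxy]phenoxy}-3,4,5-trimethoxyphenol (Ar-EFGH–OH)
Conditions: H2 (1 atm), 10% Pd/C, EtOAc–MeOH, rt
Reagents that add atoms: none
Why: Catalytic hydrogenolysis of the benzyl ether; methyl and diaryl ethers are inert, and the tetramer phenol is released with its hydroxyl on ring E at C1.

Step 15
Reactants: 24 Ar-EFGH–OH; 25 methyl bromoacetate
Product: 26 methyl (Ar-EFGH-oxy)acetate
Conditions: K2CO3, acetone, reflux
Reagents that add atoms: none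
Why: Williamson (SN2) alkylation of the least hindered phenol of the route by an α-halo ester; the O–CH2 bond formed here becomes the ring D C4–O–ring E ether.

Step 16
Reactants: 26 methyl (Ar-EFGH-oxy)acetate; 27 methyl acetoacetate
Product: 28 methyl 6-(Ar-EFGH-oxy)-3,5-dioxohexanoate
Conditions: 27 (3 equiv), NaH, THF, 0 °C; n-BuLi, 0 °C; then 26, −78 to 0 °C; aq. HCl
Reagents that add atoms: none
Why: Claisen acylation of a β-keto ester dianion; the terminal carbanion of the dianion of 27 attacks the unhindered, inductively activated aryloxyacetate, and excess dianion covers the deprotonation of the more acidic product.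

Step 17
Reactants: 28 methyl 6-(Ar-EFGH-oxy)-3,5-dioxohexanoate
Product: 29 4-hydroxy-6-[(Ar-EFGH-oxy)methyl]-2H-pyran-2-one
Conditions: DBU, toluene, 80 °C; aq. HCl
Reagents that add atoms: none
Why: Base-mediated lactonisation of a 3,5-dioxo ester to a 4-hydroxy-2-pyrone; under the amidine base only the monoanion between the two ketones forms, whose C5 enol oxygen attacks the ester with loss of methanol, so the carbon-based Claisen closure is not available at this stage.

Step 18
Reactants: 29 4-hydroxy-6-[(Ar-EFGH-oxy)methyl]-2H-pyran-2-one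
Product: 30 6-[(Ar-EFGH-oxy)methyl]-2-oxo-2H-pyran-4-yl 4-methylbenzenesulfonate
Conditions: TsCl, Et3N, CH2Cl2, 0 °C
Reagents that add atoms: 4-methylbenzenesulfonyl chloride, Cc1ccc(cc1)S(Cl)(=O)=O
Why: O-sulfonylation of the vinylogous acid; 4-hydroxy-2-pyrones react at the C4 oxygen and the tosylate turns C4 into a vinylogous acyl electrophile.

Step 19
Reactants: 30 6-[(Ar-EFGH-oxy)methyl]-2-oxo-2H-pyran-4-yl 4-methylbenzenesulfonate; 10 6-[2,6-dimethoxy-4-(2,4,6-trimethoxyphenoxy)phenoxy]-2,3,4-trimethoxyphenol (Ar-ABC–OH)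
Product: 31 4-(Ar-ABC-oxy)-6-[(Ar-EFGH-oxy)methyl]-2H-pyran-2-one
Conditions: K2CO3, MeCN, rt to 50 °C, argon
Reagents that add atoms: none
Why: Addition–elimination (vinylogous acyl substitution) at C4 of the 2-pyrone, a known reaction of 4-sulfonyloxy- and 4-halo-2-pyrones with heteroatom nucleophiles; the phenoxide of 10 adds in a conjugate sense and sulfonate leaves, so the hindered C–O bond is formed as a vinylogous ester and not as a diaryl ether.

Step 20
Reactants: 31 4-(Ar-ABC-oxy)-6-[(Ar-EFGH-oxy)methyl]-2H-pyran-2-one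
Product: 33 5-(Ar-ABC-oxy)-2-(Ar-EFGH-oxy)benzene-1,3-diol, via ring-opened enoate 32 (not isolated)
Conditions: Mg(OMe)2 (3 equiv), MeOH–THF, 0 °C to rt; then NaOMe (5 equiv), 60 °C; 1 M HCl, 0 °C; argon throughout
Reagents that add atoms: none
Why: Proposed new method: methoxide delivered from Mg(OMe)2 adds to the lactone carbonyl C2 of 31 and the C2–O1 bond breaks, giving the dienolate of enoate 32, in which the ester carbon and the C4 methylene stay cis across the former C3=C4 bond of the pyrone (this isomer is 2E by the sequence rules because the aryloxy group outranks the methylene, and it is the only geometry from which closure is possible). Under NaOMe the dienolate equilibrates with the ketone enolate at C6, made accessible by the ring E aryloxy substituent, and this carbon attacks the ester carbonyl C1 in a Claisen condensation, a 6-exo-trig closure that expels methoxide; the resulting 2,5-bis(aryloxy)cyclohex-4-ene-1,3-dione enolises at once to the resorcinol 33, whose deprotonation makes the sequence irreversible. The closest known chemistry is the base-mediated passage of triacetic acid lactone through methyl 3,5-dioxohexanoate to phloroglucinol, together with magnesium methoxide openings of 4-methoxy-2-pyrones that lead into polyketide-type aldol and Claisen aromatisations; the same sequence with aryloxy groups on C3 and C6 of the chain has not been shown. No stereocentre is formed. The selectivity needed is attack at the lactone carbonyl rather than conjugate attack at C4, which would exchange the ring C aryloxy group for methoxy: coordination of divalent magnesium to the lactone carbonyl and screening of C4 by the doubly ortho-substituted ring C are relied on, and NaOMe is added only after the pyrone is consumed, when C3 is part of an electron-rich dienolate and no longer an acceptor. The more stable C4 carbanion cannot cyclise (it would give a four-membered ring) and relactonisation through the C5 enolate oxygen only regenerates 31, so both are resting states that drain into the irreversible six-membered closure. Overall 31 is isomerised to 33, the methanol taken up in the opening being released in the closure.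

Step 21
Reactants: 33 5-(Ar-ABC-oxy)-2-(Ar-EFGH-oxy)benzene-1,3-diol
Product: 34 CNP0206369.0
Conditions: BBr3 (60 equiv), CH2Cl2, −78 °C to rt; MeOH then H2O, 0 °C; argon; reversed-phase chromatography with acidified eluent
Reagents that add atoms: none
Why: Lewis-acid cleavage of aryl methyl ethers; BBr3 coordinates each methoxy oxygen and bromide attacks the methyl carbon (SN2), while the diaryl ether oxygens have no sp3 carbon to be attacked and should remain; the aryl borates are hydrolysed on work-up.

## Compound list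

1 | 5-fluoro-1,2,3-trimethoxybenzene | COc1cc(F)cc(OC)c1OC | starting material
2 | 6-fluoro-2,3,4-trimethoxybenzaldehyde | COc1cc(F)c(C=O)c(OC)c1OC | intermediate
3 | 2,4,6-trimethoxyphenol | COc1cc(OC)c(O)c(OC)c1 | starting material
4 | 4-fluoro-2,6-dimethoxybenzaldehyde | COc1cc(F)cc(OC)c1C=O | starting material
5 | 2,6-dimethoxy-4-(2,4,6-trimethoxyphenoxy)benzaldehyde | COc1cc(OC)c(c(OC)c1)Oc1cc(OC)c(C=O)c(OC)c1 | intermediate
6 | 2,6-dimethoxy-4-(2,4,6-trimethoxyphenoxy)phenyl formate | COc1cc(OC)c(c(OC)c1)Oc1cc(OC)c(OC=O)c(OC)c1 | intermediate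
7 | 2,6-dimethoxy-4-(2,4,6-trimethoxyphenoxy)phenol | COc1cc(OC)c(c(OC)c1)Oc1cc(OC)c(O)c(OC)c1 | intermediate
8 | 6-[2,6-dimethoxy-4-(2,4,6-trimethoxyphenoxy)phenoxy]-2,3,4-trimethoxybenzaldehyde | COc1cc(OC)c(c(OC)c1)Oc1cc(OC)c(c(OC)c1)Oc1cc(OC)c(OC)c(OC)c1C=O | intermediate
9 | 6-[2,6-dimethoxy-4-(2,4,6-trimethoxyphenoxy)phenoxy]-2,3,4-trimethoxyphenyl formate | COc1cc(OC)c(c(OC)c1)Oc1cc(OC)c(c(OC)c1)Oc1cc(OC)c(OC)c(OC)c1OC=O | intermediate
10 | 6-[2,6-dimethoxy-4-(2,4,6-trimethoxyphenoxy)phenoxy]-2,3,4-trimethoxyphenol (Ar-ABC–OH) | COc1cc(OC)c(c(OC)c1)Oc1cc(OC)c(c(OC)c1)Oc1cc(OC)c(OC)c(OC)c1O | intermediate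
11 | 3,4,5-trimethoxyphenol | COc1cc(O)cc(OC)c1OC | starting material
12 | 5-(benzyloxy)-1,2,3-trimethoxybenzene | COc1cc(OCc2ccccc2)cc(OC)c1OC | intermediate
13 | 6-(benzyloxy)-2,3,4-trimethoxybenzaldehyde | COc1cc(OCc2ccccc2)c(C=O)c(OC)c1OC | intermediate
14 | 6-(benzyloxy)-2,3,4-trimethoxyphenyl formate | COc1cc(OCc2ccccc2)c(OC=O)c(OC)c1OC | intermediate
15 | 6-(benzyloxy)-2,3,4-trimethoxyphenol | COc1cc(OCc2ccccc2)c(O)c(OC)c1OC | intermediate
16 | 4-[6-(benzyloxy)-2,3,4-trimethoxyphenoxy]-2,6-dimethoxybenzaldehyde | c1ccccc1COc1cc(OC)c(OC)c(OC)c1Oc1cc(OC)c(C=O)c(OC)c1 | intermediate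
17 | 4-[6-(benzyloxy)-2,3,4-trimethoxyphenoxy]-2,6-dimethoxyphenyl formate | c1ccccc1COc1cc(OC)c(OC)c(OC)c1Oc1cc(OC)c(OC=O)c(OC)c1 | intermediate
18 | 4-[6-(benzyloxy)-2,3,4-trimethoxyphenoxy]-2,6-dimethoxyphenol | c1ccccc1COc1cc(OC)c(OC)c(OC)c1Oc1cc(OC)c(O)c(OC)c1 | intermediate
19 | 6-{4-[6-(benzyloxy)-2,3,4-trimethoxyphenoxy]-2,6-dimethoxyphenoxy}-2,3,4-trimethoxybenzaldehyde | c1ccccc1COc1cc(OC)c(OC)c(OC)c1Oc1cc(OC)c(c(OC)c1)Oc1cc(OC)c(OC)c(OC)c1C=O | intermediate
20 | 6-{4-[6-(benzyloxy)-2,3,4-trimethoxyphenoxy]-2,6-dimethoxyphenoxy}-2,3,4-trimethoxyphenyl formate | c1ccccc1COc1cc(OC)c(OC)c(OC)c1Oc1cc(OC)c(c(OC)c1)Oc1cc(OC)c(OC)c(OC)c1OC=O | intermediate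
21 | 6-{4-[6-(benzyloxy)-2,3,4-trimethoxyphenoxy]-2,6-dimethoxyphenoxy}-2,3,4-trimethoxyphenol | c1ccccc1COc1cc(OC)c(OC)c(OC)c1Oc1cc(OC)c(c(OC)c1)Oc1cc(OC)c(OC)c(OC)c1O | intermediate
22 | 5-iodo-1,2,3-trimethoxybenzene | COc1cc(I)cc(OC)c1OC | starting material
23 | 1-(benzyloxy)-2-{3,5-dimethoxy-4-[3,4,5-trimethoxy-2-(3,4,5-trimethoxyphenoxy)phenoxy]phenoxy}-3,4,5-trimethoxybenzene | c1ccccc1COc1cc(OC)c(OC)c(OC)c1Oc1cc(OC)c(c(OC)c1)Oc1cc(OC)c(OC)c(OC)c1Oc1cc(OC)c(OC)c(OC)c1 | intermediate
24 | 2-{3,5-dimethoxy-4-[3,4,5-trimethoxy-2-(3,4,5-trimethoxyphenoxy)phenoxy]phenoxy}-3,4,5-trimethoxyphenol (Ar-EFGH–OH) | Oc1cc(OC)c(OC)c(OC)c1Oc1cc(OC)c(c(OC)c1)Oc1cc(OC)c(OC)c(OC)c1Oc1cc(OC)c(OC)c(OC)c1 | intermediate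
25 | methyl bromoacetate | COC(=O)CBr | starting material
26 | methyl (Ar-EFGH-oxy)acetate | COC(=O)COc1cc(OC)c(OC)c(OC)c1Oc1cc(OC)c(c(OC)c1)Oc1cc(OC)c(OC)c(OC)c1Oc1cc(OC)c(OC)c(OC)c1 | intermediate
27 | methyl acetoacetate | COC(=O)CC(C)=O | starting material
28 | methyl 6-(Ar-EFGH-oxy)-3,5-dioxohexanoate | COC(=O)CC(=O)CC(=O)COc1cc(OC)c(OC)c(OC)c1Oc1cc(OC)c(c(OC)c1)Oc1cc(OC)c(OC)c(OC)c1Oc1cc(OC)c(OC)c(OC)c1 | intermediate
29 | 4-hydroxy-6-[(Ar-EFGH-oxy)methyl]-2H-pyran-2-one | O=C1C=C(O)C=C(COc2cc(OC)c(OC)c(OC)c2Oc2cc(OC)c(c(OC)c2)Oc2cc(OC)c(OC)c(OC)c2Oc2cc(OC)c(OC)c(OC)c2)O1 | intermediate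
30 | 6-[(Ar-EFGH-oxy)methyl]-2-oxo-2H-pyran-4-yl 4-methylbenzenesulfonate | O=C1C=C(OS(=O)(=O)c2ccc(C)cc2)C=C(COc2cc(OC)c(OC)c(OC)c2Oc2cc(OC)c(c(OC)c2)Oc2cc(OC)c(OC)c(OC)c2Oc2cc(OC)c(OC)c(OC)c2)O1 | intermediate
31 | 4-(Ar-ABC-oxy)-6-[(Ar-EFGH-oxy)methyl]-2H-pyran-2-one | O=C1C=C(Oc2c(OC)c(OC)c(OC)cc2Oc2c(OC)cc(Oc3c(OC)cc(OC)cc3OC)cc2OC)C=C(COc2cc(OC)c(OC)c(OC)c2Oc2cc(OC)c(c(OC)c2)Oc2cc(OC)c(OC)c(OC)c2Oc2cc(OC)c(OC)c(OC)c2)O1 | intermediate
32 | methyl (2E)-3-(Ar-ABC-oxy)-6-(Ar-EFGH-oxy)-5-oxohex-2-enoate (ester carbon and C4 methylene cis) | COC(=O)/C=C(\CC(=O)COc1cc(OC)c(OC)c(OC)c1Oc1cc(OC)c(c(OC)c1)Oc1cc(OC)c(OC)c(OC)c1Oc1cc(OC)c(OC)c(OC)c1)Oc1c(OC)c(OC)c(OC)cc1Oc1c(OC)cc(Oc2c(OC)cc(OC)cc2OC)cc1OC | intermediate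
33 | 5-(Ar-ABC-oxy)-2-(Ar-EFGH-oxy)benzene-1,3-diol (nonadeca-O-methyl octamer, ring D diol free) | COc1cc(OC)c(c(OC)c1)Oc1cc(OC)c(c(OC)c1)Oc1cc(OC)c(OC)c(OC)c1Oc1cc(O)c(c(O)c1)Oc1cc(OC)c(OC)c(OC)c1Oc1cc(OC)c(c(OC)c1)Oc1cc(OC)c(OC)c(OC)c1Oc1cc(OC)c(OC)c(OC)c1 | intermediate
34 | CNP0206369.0: 5-{6-[2,6-dihydroxy-4-(2,4,6-trihydroxyphenoxy)phenoxy]-2,3,4-trihydroxyphenoxy}-2-(2-{3,5-dihydroxy-4-[3,4,5-trihydroxy-2-(3,4,5-trihydroxyphenoxy)phenoxy]phenoxy}-3,4,5-trihydroxyphenoxy)benzene-1,3-diol | Oc1cc(O)c(Oc2cc(O)c(Oc3cc(O)c(O)c(O)c3Oc3cc(O)c(Oc4cc(O)c(O)c(O)c4Oc4cc(O)c(Oc5cc(O)c(O)c(O)c5Oc5cc(O)c(O)c(O)c5)c(O)c4)c(O)c3)c(O)c2)c(O)c1 | target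

## Step count and least certain steps

Total: 21 steps. Longest linear sequence: 16 steps (steps 6 to 21, from 11). The trimer branch (steps 1 to 5) joins at step 19.

**Step 20 (key step, the one carrying the new-method label).** Most likely failure: methoxide adds in a conjugate sense at C4 of the pyrone, or at C3 of the neutral open chain, and expels the ring C phenoxide, so the trimer is lost before the carbocycle closes. The second risk is stalling, because the ester of a vinylogous carbonate is a weak acceptor and the chain rests as the stabilised dienolate or relactonises. Retro-Claisen cleavage of the C4–C5 bond by methoxide at the ketone is the third.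
Fallback by known chemistry only, setting out from trimer phenol 10 and continuing the SNAr/Baeyer–Villiger iteration through ring D instead of folding it:
- 10 and 4 (Cs2CO3, DMSO) should give the tetramer A–D aldehyde F1; mCPBA and methanolysis convert it through formate F2 into phenol F3.
- F3 and 2 give the pentamer aldehyde F4, then formate F5 and phenol F6.
- F6 and 4 give the hexamer aldehyde F7, then formate F8 and phenol F9.
- F9 and 2 give the heptamer aldehyde F10, then formate F11 and phenol F12.
- Copper-catalysed coupling of F12 with 22 under the conditions of step 13 gives the henicosa-O-methyl octamer F13, and BBr3 as in step 21 returns to the route at target 34.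

This fallback gives up convergence and makes the tetramer line and the pyrone unnecessary, but every bond is formed by a reaction already used in steps 2 to 5 and 13.

**Step 19.** Most likely failure: the hindered phenoxide attacks the sulfonyl sulfur (tosyl transfer to the phenol with return of the pyronate) or the lactone carbonyl, instead of adding at C4. Fallback, setting out from 29: bromination of the vinylogous acid (Bu4NBr, P2O5, toluene, 100 °C) gives 4-bromo-6-[(Ar-EFGH-oxy)methyl]-2H-pyran-2-one F14, which has no second electrophilic centre at the leaving group; its addition–elimination with 10 and K2CO3 returns to the route at 31.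

**Step 21.** Most likely failure: incomplete cleavage spread over nineteen sites, combined with oxidative decay of the pyrogallol-type rings during isolation of the very polar product. Fallback, setting out from 33: after BBr3 treatment and quench the crude polyphenol is acetylated directly (Ac2O, pyridine) to the henicosaacetate F15, which is stable and can be chromatographed on silica; partially methylated acetates are separated and resubmitted. Deacetylation of F15 (cat. NaOMe, degassed MeOH, 0 °C, acidic resin quench under argon) returns to 34.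

**Step 16.** Most likely failure: proton transfer instead of acylation, either enolisation of the aryloxyacetate by the strongly basic dianion or quenching of the dianion by the product, leaving the valuable ester 26 largely unconverted. Fallback, setting out from 24: alkylation with 2-chloro-N-methoxy-N-methylacetamide (K2CO3, NaI, DMF) gives the Weinreb amide F16; acylation of the lithium dienolate of 2,2,6-trimethyl-4H-1,3-dioxin-4-one (LiHMDS, THF, −78 °C) gives the keto-dioxinone F17. Thermolysis of F17 in toluene at 110 °C releases acetone, and the acylketene is trapped by the enol oxygen to return to the route at 29, which also bypasses step 17.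

**Step 13.** Most likely failure: the doubly ortho-oxygenated phenoxide binds copper as a chelate and turnover stops, with slow reduction of the aryl iodide. Fallback, setting out from 21: SNAr with 4 (Cs2CO3, DMSO) gives the aldehyde F18; mCPBA and methanolysis give, through formate F19, the phenol F20; methylation (MeI, K2CO3, acetone) returns to the route at 23.

**Step 4 (the same concern applies to step 11).** Most likely failure: slow substitution, because the methoxy group para to fluorine feeds electron density into the reacting carbon; at the temperature then needed, oxidation of the phenoxide and base-induced decay of the aldehyde compete. Fallback, setting out from 7: Rieche formylation of purchased 5-bromo-1,2,3-trimethoxybenzene gives 6-bromo-2,3,4-trimethoxybenzaldehyde F21; an Ullmann coupling of 7 with F21 (CuI, picolinic acid, K3PO4, DMSO, 90 °C), assisted by the ortho-formyl group, returns to the route at 8.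

## Further compounds

F1 | step 20 | 4-(Ar-ABC-oxy)-2,6-dimethoxybenzaldehyde (tetramer A–D aldehyde) | COc1cc(OC)c(c(OC)c1)Oc1cc(OC)c(c(OC)c1)Oc1cc(OC)c(OC)c(OC)c1Oc1cc(OC)c(C=O)c(OC)c1
F2 | step 20 | 4-(Ar-ABC-oxy)-2,6-dimethoxyphenyl formate | COc1cc(OC)c(c(OC)c1)Oc1cc(OC)c(c(OC)c1)Oc1cc(OC)c(OC)c(OC)c1Oc1cc(OC)c(OC=O)c(OC)c1
F3 | step 20 | 4-(Ar-ABC-oxy)-2,6-dimethoxyphenol (tetramer A–D phenol) | COc1cc(OC)c(c(OC)c1)Oc1cc(OC)c(c(OC)c1)Oc1cc(OC)c(OC)c(OC)c1Oc1cc(OC)c(O)c(OC)c1
F4 | step 20 | 6-[4-(Ar-ABC-oxy)-2,6-dimethoxyphenoxy]-2,3,4-trimethoxybenzaldehyde (pentamer A–E aldehyde) | COc1cc(OC)c(c(OC)c1)Oc1cc(OC)c(c(OC)c1)Oc1cc(OC)c(OC)c(OC)c1Oc1cc(OC)c(c(OC)c1)Oc1cc(OC)c(OC)c(OC)c1C=O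
F5 | step 20 | 6-[4-(Ar-ABC-oxy)-2,6-dimethoxyphenoxy]-2,3,4-trimethoxyphenyl formate | COc1cc(OC)c(c(OC)c1)Oc1cc(OC)c(c(OC)c1)Oc1cc(OC)c(OC)c(OC)c1Oc1cc(OC)c(c(OC)c1)Oc1cc(OC)c(OC)c(OC)c1OC=O
F6 | step 20 | 6-[4-(Ar-ABC-oxy)-2,6-dimethoxyphenoxy]-2,3,4-trimethoxyphenol (pentamer A–E phenol) | COc1cc(OC)c(c(OC)c1)Oc1cc(OC)c(c(OC)c1)Oc1cc(OC)c(OC)c(OC)c1Oc1cc(OC)c(c(OC)c1)Oc1cc(OC)c(OC)c(OC)c1O
F7 | step 20 | 4-{6-[4-(Ar-ABC-oxy)-2,6-dimethoxyphenoxy]-2,3,4-trimethoxyphenoxy}-2,6-dimethoxybenzaldehyde (hexamer A–F aldehyde) | COc1cc(OC)c(c(OC)c1)Oc1cc(OC)c(c(OC)c1)Oc1cc(OC)c(OC)c(OC)c1Oc1cc(OC)c(c(OC)c1)Oc1cc(OC)c(OC)c(OC)c1Oc1cc(OC)c(C=O)c(OC)c1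
F8 | step 20 | 4-{6-[4-(Ar-ABC-oxy)-2,6-dimethoxyphenoxy]-2,3,4-trimethoxyphenoxy}-2,6-dimethoxyphenyl formate | COc1cc(OC)c(c(OC)c1)Oc1cc(OC)c(c(OC)c1)Oc1cc(OC)c(OC)c(OC)c1Oc1cc(OC)c(c(OC)c1)Oc1cc(OC)c(OC)c(OC)c1Oc1cc(OC)c(OC=O)c(OC)c1
F9 | step 20 | 4-{6-[4-(Ar-ABC-oxy)-2,6-dimethoxyphenoxy]-2,3,4-trimethoxyphenoxy}-2,6-dimethoxyphenol (hexamer A–F phenol) | COc1cc(OC)c(c(OC)c1)Oc1cc(OC)c(c(OC)c1)Oc1cc(OC)c(OC)c(OC)c1Oc1cc(OC)c(c(OC)c1)Oc1cc(OC)c(OC)c(OC)c1Oc1cc(OC)c(O)c(OC)c1
F10 | step 20 | 6-(4-{6-[4-(Ar-ABC-oxy)-2,6-dimethoxyphenoxy]-2,3,4-trimethoxyphenoxy}-2,6-dimethoxyphenoxy)-2,3,4-trimethoxybenzaldehyde (heptamer A–G aldehyde) | COc1cc(OC)c(c(OC)c1)Oc1cc(OC)c(c(OC)c1)Oc1cc(OC)c(OC)c(OC)c1Oc1cc(OC)c(c(OC)c1)Oc1cc(OC)c(OC)c(OC)c1Oc1cc(OC)c(c(OC)c1)Oc1cc(OC)c(OC)c(OC)c1C=O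
F11 | step 20 | 6-(4-{6-[4-(Ar-ABC-oxy)-2,6-dimethoxyphenoxy]-2,3,4-trimethoxyphenoxy}-2,6-dimethoxyphenoxy)-2,3,4-trimethoxyphenyl formate | COc1cc(OC)c(c(OC)c1)Oc1cc(OC)c(c(OC)c1)Oc1cc(OC)c(OC)c(OC)c1Oc1cc(OC)c(c(OC)c1)Oc1cc(OC)c(OC)c(OC)c1Oc1cc(OC)c(c(OC)c1)Oc1cc(OC)c(OC)c(OC)c1OC=O
F12 | step 20 | 6-(4-{6-[4-(Ar-ABC-oxy)-2,6-dimethoxyphenoxy]-2,3,4-trimethoxyphenoxy}-2,6-dimethoxyphenoxy)-2,3,4-trimethoxyphenol (heptamer A–G phenol) | COc1cc(OC)c(c(OC)c1)Oc1cc(OC)c(c(OC)c1)Oc1cc(OC)c(OC)c(OC)c1Oc1cc(OC)c(c(OC)c1)Oc1cc(OC)c(OC)c(OC)c1Oc1cc(OC)c(c(OC)c1)Oc1cc(OC)c(OC)c(OC)c1O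
F13 | step 20 | henicosa-O-methyl ether of 34 (fully methylated octamer A–H) | COc1cc(OC)c(c(OC)c1)Oc1cc(OC)c(c(OC)c1)Oc1cc(OC)c(OC)c(OC)c1Oc1cc(OC)c(c(OC)c1)Oc1cc(OC)c(OC)c(OC)c1Oc1cc(OC)c(c(OC)c1)Oc1cc(OC)c(OC)c(OC)c1Oc1cc(OC)c(OC)c(OC)c1
F14 | step 19 | 4-bromo-6-[(Ar-EFGH-oxy)methyl]-2H-pyran-2-one | O=C1C=C(Br)C=C(COc2cc(OC)c(OC)c(OC)c2Oc2cc(OC)c(c(OC)c2)Oc2cc(OC)c(OC)c(OC)c2Oc2cc(OC)c(OC)c(OC)c2)O1
F15 | step 21 | henicosa-O-acetate of 34 | CC(=O)Oc1cc(OC(C)=O)c(Oc2cc(OC(C)=O)c(Oc3cc(OC(C)=O)c(OC(C)=O)c(OC(C)=O)c3Oc3cc(OC(C)=O)c(Oc4cc(OC(C)=O)c(OC(C)=O)c(OC(C)=O)c4Oc4cc(OC(C)=O)c(Oc5cc(OC(C)=O)c(OC(C)=O)c(OC(C)=O)c5Oc5cc(OC(C)=O)c(OC(C)=O)c(OC(C)=O)c5)c(OC(C)=O)c4)c(OC(C)=O)c3)c(OC(C)=O)c2)c(OC(C)=O)c1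
F16 | step 16 | N-methoxy-N-methyl-2-(Ar-EFGH-oxy)acetamide | CON(C)C(=O)COc1cc(OC)c(OC)c(OC)c1Oc1cc(OC)c(c(OC)c1)Oc1cc(OC)c(OC)c(OC)c1Oc1cc(OC)c(OC)c(OC)c1
F17 | step 16 | 2,2-dimethyl-6-[3-(Ar-EFGH-oxy)-2-oxopropyl]-4H-1,3-dioxin-4-one | CC1(C)OC(=O)C=C(CC(=O)COc2cc(OC)c(OC)c(OC)c2Oc2cc(OC)c(c(OC)c2)Oc2cc(OC)c(OC)c(OC)c2Oc2cc(OC)c(OC)c(OC)c2)O1
F18 | step 13 | 4-(6-{4-[6-(benzyloxy)-2,3,4-trimethoxyphenoxy]-2,6-dimethoxyphenoxy}-2,3,4-trimethoxyphenoxy)-2,6-dimethoxybenzaldehyde | c1ccccc1COc1cc(OC)c(OC)c(OC)c1Oc1cc(OC)c(c(OC)c1)Oc1cc(OC)c(OC)c(OC)c1Oc1cc(OC)c(C=O)c(OC)c1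
F19 | step 13 | 4-(6-{4-[6-(benzyloxy)-2,3,4-trimethoxyphenoxy]-2,6-dimethoxyphenoxy}-2,3,4-trimethoxyphenoxy)-2,6-dimethoxyphenyl formate | c1ccccc1COc1cc(OC)c(OC)c(OC)c1Oc1cc(OC)c(c(OC)c1)Oc1cc(OC)c(OC)c(OC)c1Oc1cc(OC)c(OC=O)c(OC)c1
F20 | step 13 | 4-(6-{4-[6-(benzyloxy)-2,3,4-trimethoxyphenoxy]-2,6-dimethoxyphenoxy}-2,3,4-trimethoxyphenoxy)-2,6-dimethoxyphenol | c1ccccc1COc1cc(OC)c(OC)c(OC)c1Oc1cc(OC)c(c(OC)c1)Oc1cc(OC)c(OC)c(OC)c1Oc1cc(OC)c(O)c(OC)c1
F21 | step 4 | 6-bromo-2,3,4-trimethoxybenzaldehyde | COc1cc(Br)c(C=O)c(OC)c1OC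
A1 | alternative 1 | 2-[(tert-butyldimethylsilyl)oxy]-3-methoxy-5-(2,4,6-trimethoxyphenoxy)phenol | COc1cc(Oc2c(OC)cc(OC)cc2OC)cc(O)c1O[Si](C)(C)C(C)(C)C
A2 | alternative 1 | 2-(ethynyloxy)-1,3,5-trimethoxybenzene | C#COc1c(OC)cc(OC)cc1OC
A3 | alternative 1 | 3-methoxy-4-[(tert-butyldimethylsilyl)oxy]cyclobut-2-en-1-one (racemic) | COC1=CC(=O)C1O[Si](C)(C)C(C)(C)C
A4 | alternative 2 | 6-[2,6-dimethoxy-4-(2,4,6-trimethoxyphenoxy)phenoxy]-2,3,4-trimethoxyphenol (identical with 10) | COc1cc(OC)c(c(OC)c1)Oc1cc(OC)c(c(OC)c1)Oc1cc(OC)c(OC)c(OC)c1O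
A5 | alternative 2 | 4-{(Z)-2-[2,6-dimethoxy-4-(2,4,6-trimethoxyphenoxy)phenoxy]ethenyl}-2,3,4-trimethoxycyclobut-2-en-1-one (racemic) | COC1=C(OC)C(OC)(/C=C\Oc2c(OC)cc(Oc3c(OC)cc(OC)cc3OC)cc2OC)C1=O
A6 | alternative 3 | octamer with the ring A triol free and rings B to H as methyl ethers | Oc1cc(O)c(c(O)c1)Oc1cc(OC)c(c(OC)c1)Oc1cc(OC)c(OC)c(OC)c1Oc1cc(OC)c(c(OC)c1)Oc1cc(OC)c(OC)c(OC)c1Oc1cc(OC)c(c(OC)c1)Oc1cc(OC)c(OC)c(OC)c1Oc1cc(OC)c(OC)c(OC)c1
A7 | alternative 3 | methyl 6-aryloxy-3,5-dioxohexanoate of the nonadeca-O-methyl heptamer B–H (bonded through ring B) | COC(=O)CC(=O)CC(=O)COc1cc(OC)c(c(OC)c1)Oc1cc(OC)c(OC)c(OC)c1Oc1cc(OC)c(c(OC)c1)Oc1cc(OC)c(OC)c(OC)c1Oc1cc(OC)c(c(OC)c1)Oc1cc(OC)c(OC)c(OC)c1Oc1cc(OC)c(OC)c(OC)c1
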